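## Retrosynthetic overview

- The C4–aryl bond is cut last: Suzuki coupling of 4-bromo-3,6-dihydroxy-5-methoxy-2-naphthaldehyde and 3,4-dimethoxyphenylboronic acid.
- The CHO carbon is removed and ring A is taken back to its ortho-quinone monoketal. In that form the other ring is an ordinary benzenoid 2-bromophenol that formylates at its one free ortho carbon. The aromatic naphthol would offer only a poorly reactive beta position.
- Key disconnection, the C5–OMe bond: oxidative C–H methoxylation and dearomatisation of 1-bromonaphthalene-2,7-diol with PhI(OAc)2/MeOH. This forms the C–O bond, tells the two phenols apart and masks the C6 hydroxyl as a ketone.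
- 1-Bromonaphthalene-2,7-diol comes from symmetric naphthalene-2,7-diol and NBS.
- No ring is built. Rings A and B are bought as the naphthalenediol and ring C as the boronic acid.

Assumption: the SMILES has no stereocentre, and the C4–aryl axis (only H ortho on the dimethoxyphenyl ring) rotates freely at room temperature. The target is therefore treated as achiral and nothing has to be set.

Target numbering used below: C2 CHO, C3 OH, C4 aryl, C5 OMe, C6 OH.

## Route

Step 1
Reactants: 1 naphthalene-2,7-diol
Product: 2 1-bromonaphthalene-2,7-diol
Conditions: NBS (1.0 equiv), MeCN, −10 to 0 °C, 1 h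
Reagents that add atoms: N-bromosuccinimide, O=C1CCC(=O)N1Br
Why: Electrophilic aromatic bromination: a 2-naphthol reacts fastest at the alpha carbon next to its OH, the two such carbons of 1 are equivalent, and one equivalent of NBS at low temperature stops at the monobromide because the first bromine deactivates the system.

Step 2
Reactants: 2 1-bromonaphthalene-2,7-diol
Product: 4 8-bromo-7-hydroxy-1,1-dimethoxynaphthalen-2(1H)-one, via 8-bromo-1-methoxynaphthalene-2,7-diol 3 (not isolated)
Conditions: PhI(OAc)2 (2.1 equiv), MeOH (0.05 M), 0 °C to rt, 1 h
Reagents that add atoms: methanol, CO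
Why: Trivalent-iodine oxidative dearomatisation (two successive C–O bond formations at a 2-naphthol alpha carbon, ending at the ortho-quinone monoketal): the unbrominated half is the more electron-rich and the only one with a free alpha C–H, the first methoxy group makes the second oxidation faster than the first, the sp3 ketal carbon relieves peri strain against the in-plane bromine, and the remaining push-pull bromophenol is too electron-poor to be oxidised further.

Step 3
Reactants: 4 8-bromo-7-hydroxy-1,1-dimethoxynaphthalen-2(1H)-one
Product: 7 4-bromo-3,6-dihydroxy-5-methoxy-2-naphthaldehyde, via hydroxymethyl ketal 5 (not isolated), via formyl carbinol ketal 6 (not isolated)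
Conditions: MgCl2 (anhydrous, 2.5 equiv), Et3N (4 equiv), (CH2O)n (1.2 equiv CH2O, in portions), THF, 65 °C, 6 h; then 1 M HCl
Reagents that add atoms: formaldehyde (as paraformaldehyde), C=O
Why: Proposed new method: a Casnati–Skattebøl ortho-formylation made redox-neutral, in which the magnesium phenoxide of 4 (a benzenoid 2-bromophenol whose only free ortho carbon is the one required) adds to one formaldehyde to give the benzylic magnesium alkoxide of 5, and the hydride that such an alkoxide normally hands to a second formaldehyde is instead passed, through a six-membered Oppenauer/Meerwein–Ponndorf–Verley transition state between two magnesium-bound molecules, to the ketone of the ortho-quinone monoketal (chelated through its C=O and a ketal OMe), so that 6 forms and loses methanol irreversibly to give the naphthalene 7; magnesium methoxide made by stray hydride transfer to formaldehyde can return that hydride to the ketal, so aromatisation is the thermodynamic sink, no external reductant endangers the labile C–Br bond, and the unmasked naphthol keeps only an unreactive beta ortho carbon; the closest known reaction types are the MgCl2/Et3N/paraformaldehyde formylation of 2-bromophenol, the magnesium Oppenauer oxidation and the reductive aromatisation of quinone monoketals.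

Step 4
Reactants: 7 4-bromo-3,6-dihydroxy-5-methoxy-2-naphthaldehyde; 8 (3,4-dimethoxyphenyl)boronic acid (1.5 equiv)
Product: 9 vitrofolal B, 4-(3,4-dimethoxyphenyl)-3,6-dihydroxy-5-methoxy-2-naphthaldehyde
Conditions: Pd(OAc)2 (3 mol %), SPhos (2-dicyclohexylphosphino-2′,6′-dimethoxybiphenyl, 6 mol %), K3PO4 (3.5 equiv), degassed 1,4-dioxane/H2O 5:1, 80 °C, argon; then dilute HCl to pH 4
Reagents that add atoms: none
Why: Suzuki–Miyaura coupling: the bulky electron-rich ligand lets zerovalent palladium insert into the peri-crowded C4–Br bond and couple it to an unhindered boronic acid faster than protodebromination, free phenols and salicylaldehydes are tolerated as their potassium salts, and no stereocentre or stable axis is created.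

## Compound list

1 | naphthalene-2,7-diol | Oc1ccc2ccc(O)cc2c1 | starting material
2 | 1-bromonaphthalene-2,7-diol | Oc1ccc2ccc(O)c(Br)c2c1 | intermediate
3 | 8-bromo-1-methoxynaphthalene-2,7-diol (not isolated) | COc1c(O)ccc2ccc(O)c(Br)c12 | intermediate
4 | 8-bromo-7-hydroxy-1,1-dimethoxynaphthalen-2(1H)-one | COC1(OC)C(=O)C=Cc2ccc(O)c(Br)c21 | intermediate
5 | 8-bromo-7-hydroxy-6-(hydroxymethyl)-1,1-dimethoxynaphthalen-2(1H)-one (not isolated) | COC1(OC)C(=O)C=Cc2cc(CO)c(O)c(Br)c21 | intermediate
6 | 4-bromo-3,6-dihydroxy-5,5-dimethoxy-5,6-dihydronaphthalene-2-carbaldehyde (racemic at the transient carbinol carbon, not isolated) | COC1(OC)C(O)C=Cc2cc(C=O)c(O)c(Br)c21 | intermediate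
7 | 4-bromo-3,6-dihydroxy-5-methoxy-2-naphthaldehyde | COc1c(O)ccc2cc(C=O)c(O)c(Br)c12 | intermediate
8 | (3,4-dimethoxyphenyl)boronic acid | COc1ccc(B(O)O)cc1OC | starting material
9 | vitrofolal B | COc1ccc(-c2c(O)c(C=O)cc3ccc(O)c(OC)c23)cc1OC | target

## Step count and risks

Total step count: 4. Longest linear sequence: 4 (1 → 2 → 4 → 7 → 9).

Three steps most likely to fail:

**Step 2.** The oxidant may attack the brominated half (ipso attack with loss of bromine), bromine may migrate, or over-oxidation may occur.
- The fallback sets out from 1 and postpones the halogen.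
- The symmetric diol 1, where no site question exists, is oxidised with PhI(OAc)2/MeOH to 7-hydroxy-1,1-dimethoxynaphthalen-2(1H)-one F1.
- Classical formylation (MgCl2, Et3N, excess paraformaldehyde, THF, reflux) then takes place at the ortho carbon remote from the ketal. It gives 3-hydroxy-5,5-dimethoxy-6-oxo-5,6-dihydronaphthalene-2-carbaldehyde F2.
- Aqueous Na2S2O4 in THF reduces this to 3,6-dihydroxy-5-methoxy-2-naphthaldehyde F3.
- NBS in MeCN at −20 °C brominates the only free alpha carbon next to a hydroxyl, and the route is rejoined at 7.

**Step 3 (the new step).** Formaldehyde may outcompete the ketal as hydride acceptor. The hydroxymethyl stage may leak into ortho-quinone methide products (methoxymethyl ethers, diarylmethanes).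
- The fallback sets out from 4 and uses known chemistry with an external oxidant and an external reductant.
- Standard Casnati–Skattebøl conditions with excess paraformaldehyde (4 equiv) give 4-bromo-3-hydroxy-5,5-dimethoxy-6-oxo-5,6-dihydronaphthalene-2-carbaldehyde F4, which is isolated.
- A brief reduction with buffered aqueous Na2S2O4 in THF at 0 °C aromatises F4, and the route is rejoined at 7.

**Step 4.** The free 1-halo-2-naphthol motif may protodebrominate through its keto tautomer, and insertion next to the peri methoxy group may be slow.
- The fallback sets out from 7 and removes the tautomer by protection.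
- MOMCl and iPr2NEt in CH2Cl2 give 4-bromo-5-methoxy-3,6-bis(methoxymethoxy)-2-naphthaldehyde F5.
- Suzuki coupling with 8 gives 4-(3,4-dimethoxyphenyl)-5-methoxy-3,6-bis(methoxymethoxy)-2-naphthaldehyde F6.
- HCl in MeOH at 40 °C followed by aqueous work-up removes both acetals, and the route is rejoined at 9.

Further compounds
F1 | step 2 | 7-hydroxy-1,1-dimethoxynaphthalen-2(1H)-one | COC1(OC)C(=O)C=Cc2ccc(O)cc21
F2 | step 2 | 3-hydroxy-5,5-dimethoxy-6-oxo-5,6-dihydronaphthalene-2-carbaldehyde | COC1(OC)C(=O)C=Cc2cc(C=O)c(O)cc21
F3 | step 2 | 3,6-dihydroxy-5-methoxy-2-naphthaldehyde | COc1c(O)ccc2cc(C=O)c(O)cc12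
F4 | step 3 | 4-bromo-3-hydroxy-5,5-dimethoxy-6-oxo-5,6-dihydronaphthalene-2-carbaldehyde | COC1(OC)C(=O)C=Cc2cc(C=O)c(O)c(Br)c21
F5 | step 4 | 4-bromo-5-methoxy-3,6-bis(methoxymethoxy)-2-naphthaldehyde | COCOc1ccc2cc(C=O)c(OCOC)c(Br)c2c1OC
F6 | step 4 | 4-(3,4-dimethoxyphenyl)-5-methoxy-3,6-bis(methoxymethoxy)-2-naphthaldehyde | COCOc1ccc2cc(C=O)c(OCOC)c(-c3ccc(OC)c(OC)c3)c2c1OC
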